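## The problem

Compound 15 is a single cyclohexene ring with nothing fused or bridged, so the task lies in four contiguous oxygenated stereocenters and five oxygen atoms of three kinds. Take C1 as the quaternary carbinol that carries the exocyclic C7, then C2 (benzoate), C3=C4 (alkene), C5 (benzoate) and C6 (free hydroxyl) round the ring. The configuration is (1S,2S,5S,6S): O1, O6 and O5 lie on one face, O2 and C7 on the other. Three oxygens end as benzoates (O7 primary, O2 and O5 allylic secondary) and two stay free (O1 tertiary, O6 secondary next to C1), so the order in which the oxygens arrive must do the work of protecting groups. Only C1 has to be set in the absolute sense: a nucleophile opening a C1–C2 epoxide at C2 ends trans to O1, and the C1 hydroxyl can then steer a syn addition to a C5=C6 alkene on its own face, fixing C6 and C5 together. The esters restrict the later steps: benzoates migrate within the cis O5/O6 pair and the O2/O1/O7 array under base, the allylic C2 and C5 esters can ionise, and any cyclohexadiene that still carries O1 and O2 can aromatise by loss of water or benzoic acid. The feature that opens the molecule is the array O7–C7–C1(O)–C2(O): read backwards it is a 2,3-epoxy alcohol whose alkene precursor has its only allylic hydroxyl on C7, while C3 to C6 need no more than an isolated C4=C5 alkene at that stage.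

## Retrosynthesis

**15 from 14: the O5–benzoyl bond.** The C5 ester is the one acyl group that cannot arrive together with its C–O bond, because a syn dihydroxylation delivers two free hydroxyls and an epoxide opening by benzoate would give the trans isomer. Triol 14 is simpler by one ester. The forward step must pick O5 (allylic, one substituted neighbour) over O6 (next to quaternary C1) and O1 (tertiary).

**14 from 12: the C5–O and C6–O bonds, cut together.** A syn dihydroxylation removes two stereocenters at once and leaves diene 12 with only C1 and C2 stereogenic. Cutting them one at a time through a C5–C6 epoxide would give a trans diol. The forward reaction must choose the C5=C6 alkene over C3=C4 and the face of the C1 hydroxyl; hydrogen bonding of that hydroxyl to an amine-ligated osmium oxidant supplies both.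

**12 from 9 (through 10 and 11): the two π bonds are traced back to one.** Addition of bromine across C4=C5 and twofold loss of HBr towards C3 and C6 moves the unsaturation into the C3=C4–C5=C6 diene. This cut is preferred over direct allylic oxidation of 9, which would place oxygen at one carbon only and with no stereocontrol. Alkene 9 is a stable, non-conjugated compound. The forward steps must eliminate without disturbing the two benzoates or aromatising the product.

**9 from 6 and 7 (through 8): the O7–benzoyl bond and the C2–O bond.** Cutting C2–O with benzoic acid 7 as the nucleophile and C2 as an epoxide carbon gives the trans O1/O2 relation and the C2 ester in one operation. Opening with water and then differentiating three hydroxyls would cost steps. Epoxy alcohol 6 has only two stereocenters, both in the oxirane. The forward opening must occur at secondary C2 and not at quaternary C1, with clean inversion.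

**6 from 5: both C–O bonds of the oxirane (key disconnection).** Removing the epoxide oxygen leaves the achiral cyclohexa-1,4-dien-1-ylmethanol 5, so all absolute stereochemistry is written by one reagent-controlled epoxidation. An auxiliary or chiral-pool approach would carry extra atoms or steps. The forward reaction must discriminate the two faces of C1=C2 and ignore C4=C5.

**5 from 1 and 2 (through 3 and 4): the C2–C3 and C1–C6 ring bonds and the oxidation level of C7.** Ester 3 is the Diels–Alder adduct of 1,3-butadiene 1 and methyl propiolate 2. The cycloaddition places the two alkenes of the skipped diene exactly where they are needed, which a Birch-type reduction of an arene would do less cleanly in the presence of a benzylic oxygen. Reduction of 3 through aldehyde 4 gives 5.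

## Roads not taken

**Alternative 1:** The cut is the C1–C2 ring bond, made by a [3,3]-sigmatropic shift that breaks a pyran C–O bond at the same time. Heating the galactal-type allyl vinyl ether A1 would give cyclohexenecarbaldehyde A2, with C7 as the aldehyde, the C2 and C5 benzoates in place, and O1 and O6 as 4-methoxybenzyl ethers.
- Merits: the absolute configuration comes from the hexose chiral pool, so there is no question of enantiomeric purity. Quaternary C1 and C2 are made in one pericyclic step. O5 and O6 are differentiated from the outset, and the C3=C4 alkene appears where it belongs without any diene chemistry.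
- Weak points: A1 needs a 2-alkoxy glycal, two ether protections, oxidation of the sugar C6 and an (E)-selective enol benzoate formation. A2 still requires aldehyde reduction, C7 benzoylation and two oxidative ether cleavages beside allylic esters. The rearrangement needs high temperature with an enol ester on board, and a boat-versus-chair choice in the transition state decides C1 and C2 together.
- Comparison: this road is better in absolute stereocontrol and in avoiding the two selective steps of the chosen plan (steps 8 and 9). The chosen plan sets against it nine steps from commodity chemicals, no protecting groups, and control elements that each act on one stereochemical question at a time.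

**Alternative 2:** The cut is the C6–O bond. The achiral para-quinol A3 would be desymmetrised by a chiral phosphoric acid carrying 2,4,6-triisopropylphenyl groups on a binaphthyl backbone. O1 forms a hemiacetal with a branched aliphatic aldehyde, and the hemiacetal hydroxyl adds to one enone to give the cis-fused dioxolane enone A4.
- Merits: A3 is reached in very few steps from a phenol. The key step is catalytic, sets C1 and C6 cis, and masks O1 and O6 together.
- Weak points: A4 still lacks both secondary benzoates and has its unsaturation in the wrong place. The C4 ketone and C2=C3 alkene must be transposed into C2–O and C3=C4 (epoxidation and a Wharton-type transposition). C5 must be oxygenated cis to O6, on the concave face of the bicycle. Any enolisation towards C5 invites β-elimination of the C6 acetal oxygen, which undoes the key step and leads to a phenol.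
- Comparison: up to the first chiral intermediate this road is as short as the chosen one and equally catalytic. The chosen plan answers with a shorter sequence after the key step, in which each later stereocenter is set with, not against, the bias of the substrate.

**Alternative 3:** The cut is the C2–C4 bond of a ring-fused cyclopropane, a one-carbon ring expansion of a pentose-derived cyclopentane. AgBF4 in wet acetone would ionise the gem-dibromocyclopropane A5, the six-membered allyl cation would be captured at C2 by the carbonyl oxygen of the C7 benzoate, and hydrolysis would give bromocyclohexene A6 with the C2 benzoate in place and O7 free.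
- Merits: the cis O5/O6 pair and its absolute configuration come from the chiral pool as an acetonide. The C2–O bond is delivered intramolecularly from C7, so its trans relation to O1 is tied to C1.
- Weak points: A5 needs a long sequence (carbocycle construction, stereoselective formation of the tertiary carbinol, face-selective dibromocarbene addition). A6 keeps a vinylic bromine at C3 that must be removed reductively beside allylic esters. The acetonide must be cleaved, and O7 and O5 still have to be benzoylated selectively.
- Comparison: this road is better at securing the C5/C6 diol, since no regio- and face-selective oxidation of a diene is needed, and it shares the final O5 selection problem. The chosen plan sets against it a much shorter route with no dehalogenation and no protecting-group removal.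

Key step: step 3

Assumption: the sense of induction in step 3 is taken from the established correlation that L-(+)-tartrate gives (2S,3S)-epoxides from (E)-2-alken-1-ols; on that basis the (1R,6R)-epoxide 6 requires the D-(−)-ester, and the configuration of 6 would be confirmed (rotation, MTPA ester) before material is committed.

Assumption: dibromide 10 and bromide 11 are drawn as single isomers; the C4/C5 configuration and the order of the two eliminations are immaterial because all such isomers converge on 12.

## Route

Step 1
Reactants: 1 1,3-butadiene; 2 methyl propiolate
Product: 3 methyl cyclohexa-1,4-diene-1-carboxylate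
Conditions: 1 (excess), toluene, BHT (cat.), sealed vessel, 110 °C, Ar
Reagents that add atoms: none
Why: Thermal Diels–Alder cycloaddition of an electron-poor alkyne to butadiene forms the C2–C3 and C1–C6 bonds and gives the skipped diene directly; exclusion of air and a radical inhibitor restrain polymerisation and aromatisation.

Step 2
Reactants: 3 methyl cyclohexa-1,4-diene-1-carboxylate
Product: 5 cyclohexa-1,4-dien-1-ylmethanol, via cyclohexa-1,4-diene-1-carbaldehyde 4 (not isolated)
Conditions: iBu2AlH (2.3 equiv), CH2Cl2, −78 → 0 °C; aq. potassium sodium tartrate
Reagents that add atoms: none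
Why: 1,2-Reduction of an α,β-unsaturated ester by an electrophilic aluminium hydride, which reduces the intermediate aldehyde faster than the ester and leaves both alkenes and the skipped arrangement untouched.

Step 3
Reactants: 5 cyclohexa-1,4-dien-1-ylmethanol
Product: 6 [(1R,6R)-7-oxabicyclo[4.1.0]hept-3-en-1-yl]methanol
Conditions: Ti(OiPr)4 (10 mol%), D-(−)-diethyl tartrate (12 mol%), t-BuOOH (2 equiv, anhydrous), 4 Å MS, CH2Cl2, −20 °C
Reagents that add atoms: tert-butyl hydroperoxide CC(C)(C)OO
Why: Sharpless asymmetric epoxidation: alcohol 5 and t-BuOOH exchange onto one titanium of the dimeric titanium tartrate complex, and the peroxide oxygen is passed to the C1=C2 alkene of the bound allylic alkoxide in a concerted transfer. The closest known cases are the epoxidations of 1-cyclohexenylmethanol and other 2,3-disubstituted primary allylic alcohols, which 5 matches around the reacting alkene. The oxirane closes by suprafacial addition of one oxygen atom to both alkene carbons at once, so the C1–O and C2–O bonds are necessarily cis. Both new stereocenters, C1 and C2, are set by the tartrate: L-(+)-tartrate gives (2S,3S)-epoxides from (E)-2-alken-1-ols, which for 5 (ring C3 as the E-substituent, ring C6 at the 2-position, same priority order at both carbons) would mean the (1S,6S)-epoxide, so the D-(−)-ester is used to obtain (1R,6R)-6. The step needs chemoselectivity for C1=C2 over C4=C5, which the mechanism secures because only an alkene whose allylic oxygen is bound to titanium is within reach of the peroxide. Molecular sieves keep the catalyst turning over and limit opening of the epoxide by isopropoxide or tartrate.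

Step 4
Reactants: 6 [(1R,6R)-7-oxabicyclo[4.1.0]hept-3-en-1-yl]methanol; 7 benzoic acid
Product: 8 (1S,6R)-6-hydroxy-6-(hydroxymethyl)cyclohex-3-en-1-yl benzoate
Conditions: 7 (1.5 equiv), Ti(OiPr)4 (1.5 equiv), CH2Cl2, rt; aq. tartaric acid work-up
Reagents that add atoms: none
Why: Titanium-assisted opening of a 2,3-epoxy alcohol by a carboxylic acid at the carbon distal to the hydroxyl: chelation through O7 and the epoxide oxygen directs benzoate to secondary C2 with inversion (SN2), giving the trans O1/O2 pair. An acyl shift from O2 to O7 would be harmless because step 5 carries either monobenzoate to 9.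

Step 5
Reactants: 8 (1S,6R)-6-hydroxy-6-(hydroxymethyl)cyclohex-3-en-1-yl benzoate
Product: 9 [(1R,6S)-6-(benzoyloxy)-1-hydroxycyclohex-3-en-1-yl]methyl benzoate
Conditions: BzCl (1.2 equiv), pyridine, CH2Cl2, 0 °C
Reagents that add atoms: benzoyl chloride O=C(Cl)c1ccccc1
Why: Acylation of a primary alcohol in the presence of a tertiary one; the C1 hydroxyl is too hindered to react under these conditions and stays free as the later director.

Step 6
Reactants: 9 [(1R,6S)-6-(benzoyloxy)-1-hydroxycyclohex-3-en-1-yl]methyl benzoate
Product: 10 [(1R,2S,4S,5S)-2-(benzoyloxy)-4,5-dibromo-1-hydroxycyclohexyl]methyl benzoate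
Conditions: Br2 (1.05 equiv), CH2Cl2, −78 °C, dark
Reagents that add atoms: bromine BrBr
Why: Anti addition of bromine to the isolated C4=C5 alkene through a bromonium ion opened trans-diaxially, as in the bromination of cyclohex-4-ene-1,2-diol derivatives; low temperature and free bromide favour the dibromide over transannular capture by the C1 hydroxyl.

Step 7
Reactants: 10 [(1R,2S,4S,5S)-2-(benzoyloxy)-4,5-dibromo-1-hydroxycyclohexyl]methyl benzoate
Product: 12 [(1R,6S)-6-(benzoyloxy)-1-hydroxycyclohexa-2,4-dien-1-yl]methyl benzoate, via allylic bromide 11 (not isolated)
Conditions: DBU (4 equiv), toluene, 80 °C, Ar, dark; used at once in step 8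
Reagents that add atoms: none
Why: Twofold E2 dehydrobromination with an amidine base, the standard entry to 5,6-dioxygenated cyclohexa-1,3-dienes from 4,5-dibromocyclohexane-1,2-diol esters. Each axial bromine has an anti-periplanar hydrogen only on its outer neighbour (C3 or C6), so no vinyl bromide can form, and the non-nucleophilic base spares the benzoates.

Step 8
Reactants: 12 [(1R,6S)-6-(benzoyloxy)-1-hydroxycyclohexa-2,4-dien-1-yl]methyl benzoate
Product: 14 [(1S,2S,5S,6S)-2-(benzoyloxy)-1,5,6-trihydroxycyclohex-3-en-1-yl]methyl benzoate, via TMEDA osmate ester 13 (not isolated)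
Conditions: OsO4 (1.05 equiv), TMEDA (1.1 equiv), CH2Cl2, −78 °C; then HCl, MeOH, rt
Reagents that add atoms: osmium tetroxide O=[Os](=O)(=O)=O
Why: Hydrogen-bond-directed dihydroxylation of an allylic alcohol: the OsO4–TMEDA complex accepts a hydrogen bond from the C1 hydroxyl and so adds to the adjacent C5=C6 alkene on the hydroxyl face, setting C5 and C6 cis to each other and to O1. Undirected osmylation would be expected at C3=C4 anti to the C2 benzoate, which is why the amine-ligated reagent is used; acidic methanolysis then frees the diol from the stable osmate ester.

Step 9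
Reactants: 14 [(1S,2S,5S,6S)-2-(benzoyloxy)-1,5,6-trihydroxycyclohex-3-en-1-yl]methyl benzoate
Product: 15 [(1S,2S,5S,6S)-2,5-bis(benzoyloxy)-1,6-dihydroxycyclohex-3-en-1-yl]methyl benzoate (CNP0128482.4)
Conditions: BzCl (1.1 equiv), pyridine, CH2Cl2, −40 → 0 °C
Reagents that add atoms: benzoyl chloride O=C(Cl)c1ccccc1
Why: Site-selective acylation of the least hindered hydroxyl: O5 is allylic with one substituted neighbour, O6 sits next to quaternary C1 and O1 is tertiary. The C5 ester is also the less congested partner of any O5/O6 acyl shift, so kinetic and thermodynamic preference point the same way.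

## Compound list

1 | 1,3-butadiene | C=CC=C | starting material
2 | methyl propiolate | C#CC(=O)OC | starting material
3 | methyl cyclohexa-1,4-diene-1-carboxylate | COC(=O)C1=CCC=CC1 | intermediate
4 | cyclohexa-1,4-diene-1-carbaldehyde (not isolated) | O=CC1=CCC=CC1 | intermediate
5 | cyclohexa-1,4-dien-1-ylmethanol | OCC1=CCC=CC1 | intermediate
6 | [(1R,6R)-7-oxabicyclo[4.1.0]hept-3-en-1-yl]methanol | OC[C@]12CC=CC[C@H]1O2 | intermediate
7 | benzoic acid | O=C(O)c1ccccc1 | starting material
8 | (1S,6R)-6-hydroxy-6-(hydroxymethyl)cyclohex-3-en-1-yl benzoate | OC[C@]1(O)CC=CC[C@@H]1OC(=O)c1ccccc1 | intermediate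
9 | [(1R,6S)-6-(benzoyloxy)-1-hydroxycyclohex-3-en-1-yl]methyl benzoate | O=C(OC[C@]1(O)CC=CC[C@@H]1OC(=O)c1ccccc1)c1ccccc1 | intermediate
10 | [(1R,2S,4S,5S)-2-(benzoyloxy)-4,5-dibromo-1-hydroxycyclohexyl]methyl benzoate | O=C(OC[C@]1(O)C[C@H](Br)[C@@H](Br)C[C@@H]1OC(=O)c1ccccc1)c1ccccc1 | intermediate
11 | [(1R,2S,5S)-2-(benzoyloxy)-5-bromo-1-hydroxycyclohex-3-en-1-yl]methyl benzoate (not isolated) | O=C(OC[C@]1(O)C[C@H](Br)C=C[C@@H]1OC(=O)c1ccccc1)c1ccccc1 | intermediate
12 | [(1R,6S)-6-(benzoyloxy)-1-hydroxycyclohexa-2,4-dien-1-yl]methyl benzoate | O=C(OC[C@]1(O)C=CC=C[C@@H]1OC(=O)c1ccccc1)c1ccccc1 | intermediate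
13 | TMEDA-chelated dioxo-osmium diolate of 14 across O5 and O6, osmium on the face of the C1 hydroxyl (not isolated) | O=C(OC[C@]1(O)[C@H]3O[Os-2]4(=O)(=O)([N+](C)(C)CC[N+]4(C)C)O[C@H]3C=C[C@@H]1OC(=O)c1ccccc1)c1ccccc1 | intermediate
14 | [(1S,2S,5S,6S)-2-(benzoyloxy)-1,5,6-trihydroxycyclohex-3-en-1-yl]methyl benzoate | O=C(OC[C@]1(O)[C@@H](O)[C@@H](O)C=C[C@@H]1OC(=O)c1ccccc1)c1ccccc1 | intermediate
15 | [(1S,2S,5S,6S)-2,5-bis(benzoyloxy)-1,6-dihydroxycyclohex-3-en-1-yl]methyl benzoate (CNP0128482.4) | O=C(OC[C@@]1(O)[C@@H](OC(=O)c2ccccc2)C=C[C@H](OC(=O)c2ccccc2)[C@@H]1O)c1ccccc1 | target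

## Step count and least certain steps

Total steps: 9. Longest linear sequence: 9 steps (from 1 and 2 to 15).

**Step 3 (key step).** The most likely failure is incomplete enantioface discrimination, combined with loss of the small, water-soluble epoxy alcohol to hydrolytic opening or extraction during work-up; air oxidation of 5 to the arene before it reacts would also drain material. The fallback sets out from 5 and comes back at 6. Epoxidation with VO(acac)2 (cat.) and t-BuOOH, directed by the same hydroxyl but not enantioselective, gives the racemic epoxy alcohol rac-(7-oxabicyclo[4.1.0]hept-3-en-1-yl)methanol F1. An acylative kinetic resolution with a lipase and vinyl acetate, the enzyme chosen by screening to acylate the (1S,6S)-antipode to [(1S,6S)-7-oxabicyclo[4.1.0]hept-3-en-1-yl]methyl acetate F2, then leaves 6 as the unreacted alcohol.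

**Step 8.** The most likely failure is osmylation at the wrong alkene or face, through competition from undirected attack at C3=C4 anti to the C2 benzoate, and acyl shifts or aromatisation while the osmate ester is cleaved. The fallback sets out from 12 and reaches 15 directly, replacing steps 8 and 9. Epoxidation with VO(acac)2 and t-BuOOH, delivered by the C1 hydroxyl to C5=C6, gives the vinyl epoxide on the hydroxyl face, [(1R,6S)-6-(benzoyloxy)-1-hydroxy-cis-2,3-epoxycyclohex-4-en-1-yl]methyl benzoate F7. Dilute aqueous acid in THF at 0 °C opens it at allylic C5 with inversion to the trans diol [(1S,2S,5R,6S)-2-(benzoyloxy)-1,5,6-trihydroxycyclohex-3-en-1-yl]methyl benzoate F8. A Mitsunobu reaction (PhCO2H, PPh3, diisopropyl azodicarboxylate) at the least hindered, allylic C5 hydroxyl inverts it again and installs the benzoate, giving 15.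

**Step 7.** The most likely failure is misdirected or incomplete elimination: 1,4-loss of HBr through C2–H to a dienyl benzoate, or aromatisation by loss of water or benzoic acid at 80 °C. The free C1 hydroxyl may also react under base, by transannular displacement of a C4 bromide or by acyl shift from O2 or O7. The fallback sets out from 10 and comes back at 12. The C1 hydroxyl is capped with Me3SiOTf and 2,6-lutidine to give the silyl ether [(1R,2S,4S,5S)-2-(benzoyloxy)-4,5-dibromo-1-(trimethylsilyloxy)cyclohexyl]methyl benzoate F4. DBU then eliminates twice, through the transient allylic bromide [(1R,2S,5S)-2-(benzoyloxy)-5-bromo-1-(trimethylsilyloxy)cyclohex-3-en-1-yl]methyl benzoate F5, to the silylated diene [(1R,6S)-6-(benzoyloxy)-1-(trimethylsilyloxy)cyclohexa-2,4-dien-1-yl]methyl benzoate F6. Bu4NF buffered with acetic acid at 0 °C releases 12.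

**Step 4.** The most likely failure is loss of regiocontrol through Lewis-acid ionisation of the C1–O bond at the tertiary centre (attack at C1 or hydride shift), or ester exchange with isopropoxide. The fallback sets out from 6 and comes back at 9. O7 is benzoylated first (BzCl, pyridine) to give the epoxy ester [(1R,6R)-7-oxabicyclo[4.1.0]hept-3-en-1-yl]methyl benzoate F3. The epoxide is then opened without Lewis acid by PhCO2Cs and PhCO2H in DMF at 80 °C, an SN2 attack at secondary C2 that gives 9 directly.

**Step 9.** The most likely failure is insufficient discrimination between O5 and O6: over-acylation, or acylation at O6 followed by acyl shift. The fallback sets out from 14 and comes back at 15. Bu2SnO in toluene with azeotropic removal of water gives the stannylene acetal across O5 and O6, 2,2-dibutyl-1,3,2-dioxastannolane F9. This activates one oxygen of the cis diol for monoacylation, and BzCl at room temperature then gives 15.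

## Further compounds

F1 | step 3 | rac-(7-oxabicyclo[4.1.0]hept-3-en-1-yl)methanol | OCC12CC=CCC1O2
F2 | step 3 | [(1S,6S)-7-oxabicyclo[4.1.0]hept-3-en-1-yl]methyl acetate | CC(=O)OC[C@@]12CC=CC[C@@H]1O2
F3 | step 4 | [(1R,6R)-7-oxabicyclo[4.1.0]hept-3-en-1-yl]methyl benzoate | O=C(OC[C@]12CC=CC[C@H]1O2)c1ccccc1
F4 | step 7 | [(1R,2S,4S,5S)-2-(benzoyloxy)-4,5-dibromo-1-(trimethylsilyloxy)cyclohexyl]methyl benzoate | O=C(OC[C@]1(O[Si](C)(C)C)C[C@H](Br)[C@@H](Br)C[C@@H]1OC(=O)c1ccccc1)c1ccccc1
F5 | step 7 | [(1R,2S,5S)-2-(benzoyloxy)-5-bromo-1-(trimethylsilyloxy)cyclohex-3-en-1-yl]methyl benzoate | O=C(OC[C@]1(O[Si](C)(C)C)C[C@H](Br)C=C[C@@H]1OC(=O)c1ccccc1)c1ccccc1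
F6 | step 7 | [(1R,6S)-6-(benzoyloxy)-1-(trimethylsilyloxy)cyclohexa-2,4-dien-1-yl]methyl benzoate | O=C(OC[C@]1(O[Si](C)(C)C)C=CC=C[C@@H]1OC(=O)c1ccccc1)c1ccccc1
F7 | step 8 | C5,C6-epoxide of 12 on the face of the C1 hydroxyl | O=C(OC[C@]1(O)[C@H]2O[C@H]2C=C[C@@H]1OC(=O)c1ccccc1)c1ccccc1
F8 | step 8 | [(1S,2S,5R,6S)-2-(benzoyloxy)-1,5,6-trihydroxycyclohex-3-en-1-yl]methyl benzoate | O=C(OC[C@]1(O)[C@@H](O)[C@H](O)C=C[C@@H]1OC(=O)c1ccccc1)c1ccccc1
F9 | step 9 | O5,O6-dibutylstannylene acetal of 14 | O=C(OC[C@]1(O)[C@H]3O[Sn](CCCC)(CCCC)O[C@H]3C=C[C@@H]1OC(=O)c1ccccc1)c1ccccc1
A1 | alternative 1 | 4-O-benzoyl-2,3-bis-O-(4-methoxybenzyl) D-galactal analogue carrying an (E)-2-(benzoyloxy)vinyl group on C5 in place of CH2OH | C1=C(OCc2ccc(OC)cc2)[C@@H](OCc2ccc(OC)cc2)[C@@H](OC(=O)c2ccccc2)[C@@H](/C=C/OC(=O)c2ccccc2)O1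
A2 | alternative 1 | 2,5-bis(benzoyloxy)-1,6-bis(4-methoxybenzyloxy)cyclohex-3-ene-1-carbaldehyde with the configuration of 15 at C1, C2, C5 and C6 | O=C[C@@]1(OCc2ccc(OC)cc2)[C@@H](OC(=O)c2ccccc2)C=C[C@H](OC(=O)c2ccccc2)[C@@H]1OCc1ccc(OC)cc1
A3 | alternative 2 | (1-hydroxy-4-oxocyclohexa-2,5-dien-1-yl)methyl benzoate | O=C(OCC1(O)C=CC(=O)C=C1)c1ccccc1
A4 | alternative 2 | cis-fused 2-isopropyl-1,3-dioxolane enone, O1/O6 acetal of the C1 benzoyloxymethyl cyclohexenone | O=C(OC[C@@]12C=CC(=O)C[C@@H]1O[C@@H](C(C)C)O2)c1ccccc1
A5 | alternative 3 | 6,6-dibromobicyclo[3.1.0]hexane with C1 hydroxyl, C7 benzoate and C5/C6 acetonide, cyclopropane anti to the acetonide | O=C(OC[C@@]1(O)[C@H]3C(Br)(Br)[C@H]3[C@@H]2OC(C)(C)O[C@H]12)c1ccccc1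
A6 | alternative 3 | 3-bromocyclohex-3-ene with C2 benzoate, free C1 and C7 hydroxyls and C5/C6 acetonide | OC[C@@]1(O)[C@@H](OC(=O)c2ccccc2)C(Br)=C[C@@H]2OC(C)(C)O[C@H]12
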